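Assumption: the SMILES is read as (3R)-6,8-dihydroxy-3-[(10S)-10-methoxyundecyl]-3,4-dihydro-1H-isochromen-1-one; but-3-enylmagnesium bromide is bought as its commercial THF solution.

**Retrosynthetic overview**
1. The lactone is the only ring made (the benzene ring is bought as resorcinol) and it is closed last: the aryl C4a–C4 bond and the C1–O2 ester bond come from a Pd-catalysed, carboxylate-directed ortho-C–H alkylation/lactonisation of unprotected 2,4-dihydroxybenzoic acid with (R)-2-[(S)-10-methoxyundecyl]oxirane.
2. 2,4-Dihydroxybenzoic acid ⇒ resorcinol + CO2 (Kolbe–Schmitt).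
3. The C14 epoxide ⇒ alkene hydrogenation ⇒ cross-metathesis of (S)-7-methoxyoct-1-ene with (R)-2-(pent-4-en-1-yl)oxirane.
4. (S)-7-Methoxyoct-1-ene ⇒ (S)-propylene oxide + pent-4-enyl Grignard, then O-methylation; (R)-2-(pent-4-en-1-yl)oxirane ⇒ (R)-epichlorohydrin + but-3-enyl Grignard, then ring closure.
5. Both stereocentres come from the chiral pool, and no bond to either stereocentre carbon is broken at any stage.

**Route**

Step 1
Reactants: 1 5-bromopent-1-ene; 2 (S)-propylene oxide [(S)-2-methyloxirane]
Product: 4 (S)-oct-7-en-2-ol, via pent-4-enylmagnesium bromide 3 (not isolated)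
Conditions: Mg, THF, 40 °C; then CuI (10 mol%), 2, THF, −30 → 0 °C; 1 M HCl work-up
Reagents that add atoms: none
Why: Copper-catalysed Grignard opening of a terminal epoxide occurs by SN2 attack at the unsubstituted CH2, so the C–O stereocentre of 2 is carried unchanged into the (S)-alcohol.

Step 2
Reactants: 4 (S)-oct-7-en-2-ol
Product: 5 (S)-7-methoxyoct-1-ene
Conditions: NaH, MeI, THF, 0 °C → rt
Reagents that add atoms: iodomethane, CI
Why: Williamson ether synthesis alkylates the alkoxide oxygen only, so the (S) centre is retained.

Step 3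
Reactants: 6 (R)-epichlorohydrin [(R)-2-(chloromethyl)oxirane]; 7 but-3-enylmagnesium bromide (0.5 M in THF)
Product: 8 (R)-1-chlorohept-6-en-2-ol
Conditions: CuI (5 mol%), THF, −40 → −20 °C; 1 M HCl work-up
Reagents that add atoms: none
Why: Copper-catalysed Grignard opening at the epoxide CH2 is much faster than chloride displacement at low temperature, and the magnesium alkoxide does not re-close below 0 °C; the stereocentre is untouched.

Step 4
Reactants: 8 (R)-1-chlorohept-6-en-2-ol
Product: 9 (R)-2-(pent-4-en-1-yl)oxirane
Conditions: NaOH (powdered), Et2O, rt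
Reagents that add atoms: none
Why: Intramolecular Williamson closure of the alkoxide onto CH2Cl keeps the C–O bond of the stereocentre, so the configuration is retained (descriptor stays R).

Step 5
Reactants: 5 (S)-7-methoxyoct-1-ene; 9 (R)-2-(pent-4-en-1-yl)oxirane
Product: 10 (R)-2-[(S)-10-methoxyundec-4-en-1-yl]oxirane (E/Z mixture)
Conditions: second-generation Grubbs catalyst (3 mol%), 1,4-benzoquinone (10 mol%), 9 (3 equiv), CH2Cl2, 40 °C
Reagents that add atoms: none
Why: Olefin cross-metathesis of two unhindered terminal alkenes is driven by loss of ethylene; excess volatile 9 steers 5 into the cross product, benzoquinone suppresses Ru–H double-bond migration, and the epoxide, ether and both stereocentres are inert (E/Z is irrelevant because the alkene is reduced next).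

Step 6
Reactants: 10 (R)-2-[(S)-10-methoxyundec-4-en-1-yl]oxirane
Product: 11 (R)-2-[(S)-10-methoxyundecyl]oxirane
Conditions: H2 (1 atm), RhCl(PPh3)3 (5 mol%), benzene/EtOH 1:1, rt
Reagents that add atoms: none
Why: Homogeneous hydrogenation with RhCl(PPh3)3 reduces the 1,2-disubstituted alkene under neutral conditions that leave the terminal epoxide, the methyl ether and both stereocentres untouched.

Step 7
Reactants: 12 resorcinol
Product: 13 2,4-dihydroxybenzoic acid
Conditions: KHCO3 (5 equiv), H2O, CO2 (1 atm), 100 °C; then conc. HCl, 0 °C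
Reagents that add atoms: potassium hydrogencarbonate, [K+].OC([O-])=O (in equilibrium with carbon dioxide, O=C=O)
Why: Kolbe–Schmitt carboxylation of the resorcinol phenoxide occurs ortho to one OH and para to the other, giving the thermodynamically favoured 2,4-dihydroxy acid.

Step 8
Reactants: 13 2,4-dihydroxybenzoic acid; 11 (R)-2-[(S)-10-methoxyundecyl]oxirane
Product: 15 (R)-6,8-dihydroxy-3-[(S)-10-methoxyundecyl]isochroman-1-one, via hydroxy acid 14 (not isolated)
Conditions: 13 (1.5 equiv), Pd(OAc)2 (10 mol%), Ac-t-Leu-OH (20 mol%), KOAc (1.5 equiv), HFIP, 75 °C, Ar, 24 h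
Reagents that add atoms: none
Why: Proposed new method: carboxylate-directed ortho-C–H alkylation/lactonisation run on a benzoic acid carrying two free phenols – the potassium carboxylate of 13 binds divalent palladium, the mono-N-protected amino acid ligand mediates concerted metalation–deprotonation at C6–H (the only C–H ortho to the carboxylate, so one regioisomer), the five-membered aryl palladacycle opens the K+/HFIP-activated epoxide at its unsubstituted CH2 (the C–O stereocentre of 11 is never touched, so (R) is carried into C3, and the remote (S)-OMe centre is unaffected), protonolysis releases the catalyst and hydroxy acid 14, which lactonises spontaneously to 15; because the cycle is redox-neutral and only acetate-basic, the phenols (C2–OH hydrogen-bonded to the carboxylate, both poorly nucleophilic in HFIP) should be neither oxidised nor O-alkylated, and the closest known reaction types are the Pd(OAc)2/mono-N-protected amino acid catalysed ortho-C–H alkylation of simple alkyl-, alkoxy- or halo-substituted benzoic acids with epoxides to 3,4-dihydroisocoumarins and the carboxylate-directed ortho-C–H arylation of unprotected salicylic acids.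

**Compound list**
1 | 5-bromopent-1-ene | C=CCCCBr | starting material
2 | (S)-propylene oxide [(S)-2-methyloxirane] | C[C@H]1CO1 | starting material
3 | pent-4-en-1-ylmagnesium bromide | C=CCCC[Mg]Br | intermediate
4 | (S)-oct-7-en-2-ol | C[C@H](O)CCCCC=C | intermediate
5 | (S)-7-methoxyoct-1-ene | CO[C@@H](C)CCCCC=C | intermediate
6 | (R)-epichlorohydrin [(R)-2-(chloromethyl)oxirane] | ClC[C@H]1CO1 | starting material
7 | but-3-en-1-ylmagnesium bromide | C=CCC[Mg]Br | starting material
8 | (R)-1-chlorohept-6-en-2-ol | ClC[C@H](O)CCCC=C | intermediate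
9 | (R)-2-(pent-4-en-1-yl)oxirane | C=CCCC[C@@H]1CO1 | intermediate
10 | (R)-2-[(S)-10-methoxyundec-4-en-1-yl]oxirane (E/Z mixture, E isomer drawn) | CO[C@@H](C)CCCC/C=C/CCC[C@@H]1CO1 | intermediate
11 | (R)-2-[(S)-10-methoxyundecyl]oxirane | CO[C@@H](C)CCCCCCCCC[C@@H]1CO1 | intermediate
12 | resorcinol (benzene-1,3-diol) | Oc1cccc(O)c1 | starting material
13 | 2,4-dihydroxybenzoic acid | OC(=O)c1ccc(O)cc1O | intermediate
14 | 2,4-dihydroxy-6-[(2R,12S)-2-hydroxy-12-methoxytridecyl]benzoic acid | CO[C@@H](C)CCCCCCCCC[C@@H](O)Cc1cc(O)cc(O)c1C(O)=O | intermediate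
15 | (R)-6,8-dihydroxy-3-[(S)-10-methoxyundecyl]isochroman-1-one | CO[C@@H](C)CCCCCCCCC[C@@H]1Cc2cc(O)cc(O)c2C(=O)O1 | target

**Totals**
Total step count: 8.
Longest linear sequence: 5 steps (1, 2, 5, 6, 8; the branch 3, 4, 5, 6, 8 is equally long).

**Three steps most likely to fail**

Step 8 (the proposed new step). The free phenols could sequester palladium as a salicylate-type chelate, the electron-rich ring could open the epoxide in HFIP by a Friedel–Crafts path, or a phenol could be O-alkylated. The fallback uses known chemistry and sets out from 13, with 11 as coupling partner. Perbenzylation (BnBr, K2CO3, DMF, 60 °C) gives benzyl 2,4-bis(benzyloxy)benzoate F1. Saponification (KOH, MeOH/THF/H2O, 60 °C; then HCl) gives 2,4-bis(benzyloxy)benzoic acid F2, an ordinary alkoxy-substituted benzoic acid of the kind for which the Pd(OAc)2/Ac-t-Leu-OH/KOAc/HFIP epoxide alkylation is established. Coupling of F2 with 11 under those conditions gives (R)-6,8-bis(benzyloxy)-3-[(S)-10-methoxyundecyl]isochroman-1-one F3. Hydrogenolysis (H2, Pd/C, EtOAc, rt) removes both benzyl ethers without touching the lactone or the aliphatic methyl ether, and the fallback comes back to the route at 15.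

Step 5. Cross-metathesis of two equally reactive terminal alkenes gives a near-statistical mixture with both homodimers, and any Ru–H double-bond migration would give chain-shortened homologues that cannot be separated. The fallback sets out from 5, with 1 as the second partner, and replaces the alkene–alkene union by a chemoselective alkyl–alkyl coupling. Hydroboration of 5 with 9-BBN (THF, rt) gives 9-[(S)-7-methoxyoctyl]-9-borabicyclo[3.3.1]nonane F4, used without isolation. Suzuki–Miyaura coupling with 1 (Pd(OAc)2, PCy3, K3PO4·H2O, THF, rt) gives (S)-12-methoxytridec-1-ene F5. Epoxidation with mCPBA (CH2Cl2, NaHCO3) gives 2-[(S)-10-methoxyundecyl]oxirane F6 as a 1:1 mixture of epimers at the oxirane carbon. Hydrolytic kinetic resolution with (R,R)-(salen)Co(OAc) [salen = N,N'-bis(3,5-di-tert-butylsalicylidene)cyclohexane-1,2-diaminate] and 0.55 equiv H2O hydrolyses the (S)-oxirane epimer to (2S,12S)-12-methoxytridecane-1,2-diol F7 and leaves the (R)-epimer. The fallback comes back to the route at 11; steps 3, 4 and 6 are then not needed.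

Step 6. The terminal epoxide may be partly reduced or isomerised during the hydrogenation, or the internal alkene may be reduced incompletely. The fallback sets out from 8, with 5 as partner, and moves the hydrogenation to a stage where no epoxide is present. Cross-metathesis of 5 with chlorohydrin 8 (second-generation Grubbs catalyst, 1,4-benzoquinone, CH2Cl2, 40 °C) gives (2R,12S)-1-chloro-12-methoxytridec-6-en-2-ol F8 as an E/Z mixture. Hydrogenation (H2, PtO2, EtOAc, rt) gives (2R,12S)-1-chloro-12-methoxytridecan-2-ol F9. Ring closure with NaOH (Et2O, rt), as in step 4, comes back to the route at 11.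

**Further compounds**
F1 | step 8 | benzyl 2,4-bis(benzyloxy)benzoate | O=C(OCc1ccccc1)c1ccc(OCc2ccccc2)cc1OCc1ccccc1
F2 | step 8 | 2,4-bis(benzyloxy)benzoic acid | OC(=O)c1ccc(OCc2ccccc2)cc1OCc1ccccc1
F3 | step 8 | (R)-6,8-bis(benzyloxy)-3-[(S)-10-methoxyundecyl]isochroman-1-one | CO[C@@H](C)CCCCCCCCC[C@@H]1Cc2cc(OCc3ccccc3)cc(OCc3ccccc3)c2C(=O)O1
F4 | step 5 | 9-[(S)-7-methoxyoctyl]-9-borabicyclo[3.3.1]nonane | CO[C@@H](C)CCCCCCB1C2CCCC1CCC2
F5 | step 5 | (S)-12-methoxytridec-1-ene | CO[C@@H](C)CCCCCCCCCC=C
F6 | step 5 | 2-[(S)-10-methoxyundecyl]oxirane (1:1 epimers at the oxirane carbon) | CO[C@@H](C)CCCCCCCCCC1CO1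
F7 | step 5 | (2S,12S)-12-methoxytridecane-1,2-diol | CO[C@@H](C)CCCCCCCCC[C@H](O)CO
F8 | step 6 | (2R,12S)-1-chloro-12-methoxytridec-6-en-2-ol (E/Z mixture, E isomer drawn) | CO[C@@H](C)CCCC/C=C/CCC[C@@H](O)CCl
F9 | step 6 | (2R,12S)-1-chloro-12-methoxytridecan-2-ol | CO[C@@H](C)CCCCCCCCC[C@@H](O)CCl
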